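The route builds ring B (the benzoic acid ring: C1 carboxyl, C2 ether, C4 methoxy, C6 pentanoyl) by a [2+2+2] cycloaddition. In ring A (C1 pentyl) the ether oxygen on C6 and the hydroxyl oxygen on C5 are ortho, and they reach C2 and the carboxyl carbon on C1 of ring B, so a catechol can tether an ethynyl ether and an ynoate. One rhodium-catalysed reaction with methoxyethyne should form C1–C2, C3–C4 and C5–C6, closing ring B and the seven-membered lactone together. The precursor is a benzyl-protected, olivetol-derived catechol bearing an O-ethynyl group and an ynoate ester with a ketal-masked pentanoyl chain. The lactone is opened at the end.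

Key step: step 13

Remark on the chemistry: the target has no stereocentre; its ortho-acylbenzoic acid can equilibrate with a cyclic 3-hydroxyphthalide tautomer, and the open keto acid as drawn is taken as the target.

Step 1
Reactants: 1 olivetol (5-pentylbenzene-1,3-diol)
Product: 2 2,4-dihydroxy-6-pentylbenzaldehyde
Conditions: POCl3, DMF, 0 °C → rt; then ice-water
Reagents that add atoms: N,N-dimethylformamide, CN(C)C=O; water, O
Why: Vilsmeier–Haack formylation: the chloroiminium ion should attack the ring carbon ortho to one hydroxyl and para to the other (beside the pentyl chain), as is usual for 5-alkylresorcinols, and aqueous work-up hydrolyses the iminium salt to the aldehyde.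

Step 2
Reactants: 2 2,4-dihydroxy-6-pentylbenzaldehyde
Product: 3 4-(benzyloxy)-2-hydroxy-6-pentylbenzaldehyde
Conditions: BnBr (1.05 equiv), K2CO3 (1.1 equiv), acetone, rt
Reagents that add atoms: benzyl bromide, BrCc1ccccc1
Why: Williamson ether synthesis: the hydroxyl para to the formyl group is the more acidic and is not tied up in a hydrogen bond to the carbonyl, so one equivalent of benzyl bromide with a weak base should alkylate it alone.

Step 3
Reactants: 3 4-(benzyloxy)-2-hydroxy-6-pentylbenzaldehyde
Product: 4 4-(benzyloxy)-2-(methoxymethoxy)-6-pentylbenzaldehyde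
Conditions: MOMCl, iPr2NEt, CH2Cl2, 0 °C → rt
Reagents that add atoms: chloromethyl methyl ether, COCCl
Why: Williamson-type O-alkylation with an α-chloro ether: the chelated phenol is capped as a MOM acetal, a group that cannot migrate between neighbouring catechol oxygens under the basic conditions of step 5.

Step 4
Reactants: 4 4-(benzyloxy)-2-(methoxymethoxy)-6-pentylbenzaldehyde
Product: 6 4-(benzyloxy)-2-(methoxymethoxy)-6-pentylphenol, via aryl formate 5 (not isolated)
Conditions: mCPBA, CH2Cl2, 0 °C → rt; aq. Na2S2O3 wash; then K2CO3 (cat.), MeOH, 0 °C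
Reagents that add atoms: 3-chloroperoxybenzoic acid, OOC(=O)c1cccc(Cl)c1
Why: Dakin-type Baeyer–Villiger oxidation: in the Criegee adduct of this electron-rich benzaldehyde the aryl group migrates to oxygen to give formate 5, which mild methanolysis cleaves to the phenol whose oxygen becomes the diaryl ether oxygen.

Step 5
Reactants: 6 4-(benzyloxy)-2-(methoxymethoxy)-6-pentylphenol; 7 trichloroethylene
Product: 8 5-(benzyloxy)-2-{[(E)-1,2-dichloroethenyl]oxy}-1-(methoxymethoxy)-3-pentylbenzene
Conditions: 7 (2 equiv), K2CO3, DMF, 70 °C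
Reagents that add atoms: none
Why: Dichlorovinyl ether formation as used in ynol ether synthesis: base converts 7 into dichloroacetylene, to which the phenoxide adds in anti fashion to give the (E)-1,2-dichlorovinyl ether.

Step 6
Reactants: 8 5-(benzyloxy)-2-{[(E)-1,2-dichloroethenyl]oxy}-1-(methoxymethoxy)-3-pentylbenzene
Product: 9 5-(benzyloxy)-2-{[(E)-1,2-dichloroethenyl]oxy}-3-pentylphenol
Conditions: conc. HCl (cat.), MeOH, rt → 40 °C
Reagents that add atoms: none
Why: Acid-catalysed acetal cleavage (transacetalisation to methanol): the MOM ether is removed while the electron-poor dichlorovinyl ether and the benzyl ether should resist dilute acid, so the phenol is freed before the acid-sensitive alkyne exists.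

Step 7
Reactants: 9 5-(benzyloxy)-2-{[(E)-1,2-dichloroethenyl]oxy}-3-pentylphenol
Product: 11 5-(benzyloxy)-2-(ethynyloxy)-3-pentylphenol, via dilithium salt 10 (not isolated)
Conditions: 9 added to n-BuLi (3.3 equiv), THF, −78 → −40 °C; then sat. aq. NH4Cl, −78 °C; crude phenol used at once
Reagents that add atoms: none
Why: Elimination and chlorine–lithium exchange (ynol ether synthesis from a 1,2-dichlorovinyl ether): n-BuLi forms the lithium phenoxide, removes the vinyl hydrogen with loss of chloride to give the chloroalkyne and exchanges the remaining chlorine for lithium, and cold protonation of 10 gives the terminal ethynyl ether, a cold lithium phenoxide being too weak a nucleophile to add to the triple bond.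

Step 8
Reactants: 12 hept-1-yn-3-ol (racemic)
Product: 13 hept-1-yn-3-one
Conditions: Dess–Martin periodinane, CH2Cl2, 0 °C → rt
Reagents that add atoms: none
Why: Dess–Martin oxidation of a secondary propargylic alcohol to the ynone under neutral conditions, which removes the only stereocentre of 12.

Step 9
Reactants: 13 hept-1-yn-3-one
Product: 14 2-butyl-2-ethynyl-1,3-dioxolane
Conditions: 1,2-bis(trimethylsilyloxy)ethane, TMSOTf (cat.), CH2Cl2, −78 → −20 °C
Reagents that add atoms: 1,2-bis(trimethylsilyloxy)ethane, C[Si](C)(C)OCCO[Si](C)(C)C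
Why: Noyori ketalisation: the silylated diol and catalytic TMSOTf form the dioxolane at low temperature, driven by hexamethyldisiloxane formation, which avoids conjugate addition of free glycol to the terminal ynone.

Step 10
Reactants: 14 2-butyl-2-ethynyl-1,3-dioxolane
Product: 16 3-(2-butyl-1,3-dioxolan-2-yl)prop-2-ynoic acid, via lithium acetylide 15 (not isolated)
Conditions: n-BuLi, THF, −78 °C; CO2 (g); then cold 1 M HCl to pH 3
Reagents that add atoms: carbon dioxide, O=C=O
Why: Deprotonation of the terminal alkyne and carboxylation of acetylide 15 with CO2; the propargylic ketal should tolerate the brief cold acidification.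

Step 11
Reactants: 11 5-(benzyloxy)-2-(ethynyloxy)-3-pentylphenol; 16 3-(2-butyl-1,3-dioxolan-2-yl)prop-2-ynoic acid
Product: 17 5-(benzyloxy)-2-(ethynyloxy)-3-pentylphenyl 3-(2-butyl-1,3-dioxolan-2-yl)prop-2-ynoate
Conditions: DCC (1.2 equiv), DMAP (5 mol%), CH2Cl2, −20 → 0 °C, 16 added last
Reagents that add atoms: none
Why: Steglich esterification: the carbodiimide activates the ynoic acid and DMAP passes the acyl group to the neutral phenol, so that neither a free phenoxide nor free acid stays beside the ethynyl ether for long.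

Step 12
Reactants: 18 chloroacetaldehyde dimethyl acetal (2-chloro-1,1-dimethoxyethane)
Product: 20 methoxyethyne, via sodium methoxyacetylide 19 (not isolated)
Conditions: NaNH2 (3.1 equiv), liquid NH3, −33 °C; then cold sat. aq. NH4Cl; distilled into cold CH2Cl2 and used fresh
Reagents that add atoms: none
Why: Double base-induced elimination (of HCl, then of methanol) from the chloroacetal, driven by formation of the sodium acetylide 19, which is protonated on quenching to the low-boiling alkyne.

Step 13
Reactants: 17 5-(benzyloxy)-2-(ethynyloxy)-3-pentylphenyl 3-(2-butyl-1,3-dioxolan-2-yl)prop-2-ynoate; 20 methoxyethyne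
Product: 21 8-(benzyloxy)-1-(2-butyl-1,3-dioxolan-2-yl)-3-methoxy-6-pentyl-11H-dibenzo[b,e][1,4]dioxepin-11-one
Conditions: [Rh(cod)2]BF4 (10 mol%), rac-BINAP (10 mol%), H2 then Ar (catalyst activation), CH2Cl2, rt; 17 added over 6 h to 20 (5 equiv)
Reagents that add atoms: none
Why: Proposed new method: the cationic monovalent rhodium–BINAP fragment should bind the electron-rich ethynyl ether and the electron-poor ynoate that the ortho-phenylene tether of 17 holds side by side and couple them oxidatively to a rhodacyclopentadiene of trivalent rhodium (bond C1–C2 of ring B), after which 20 inserts and reductive elimination forms C3–C4 and C5–C6 and returns monovalent rhodium. The closest known reaction type is the cationic rhodium/bisphosphine-catalysed [2+2+2] cycloaddition of tethered diynes (five- and six-membered tethers) with terminal alkynes to fused benzenes, which has not been shown for a seven-membered ether–ester tether or for this alkyne pair. The seven-membered lactone ring closes in the oxidative coupling, a 7-exo-dig-type closure with respect to both tethered alkynes, and the benzene ring B closes when the inserted two-carbon unit is joined to the far end of the metallacycle by reductive elimination. No stereocentre is formed. The step needs one orientation of 20, with its oxygen-bearing carbon on the CH terminus (C3) and its CH carbon on the ketal-bearing terminus (C6); the bulk of the quaternary dioxolane and the matched polarity of each new bond (nucleophilic β-carbon of an ynol ether to an electrophilic carbon) should secure it. Slow addition of 17 to excess 20 should hold back self-coupling of the diyne, the chemoselectivity the step also needs.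

Step 14
Reactants: 21 8-(benzyloxy)-1-(2-butyl-1,3-dioxolan-2-yl)-3-methoxy-6-pentyl-11H-dibenzo[b,e][1,4]dioxepin-11-one
Product: 22 1-(2-butyl-1,3-dioxolan-2-yl)-8-hydroxy-3-methoxy-6-pentyl-11H-dibenzo[b,e][1,4]dioxepin-11-one
Conditions: H2 (1 atm), 10% Pd/C, EtOAc, rt
Reagents that add atoms: none
Why: Catalytic hydrogenolysis of the benzyl aryl ether; the ketone is still a ketal, so no benzylic carbonyl is exposed to hydrogen, and the lactone and dioxolane should be inert.

Step 15
Reactants: 22 1-(2-butyl-1,3-dioxolan-2-yl)-8-hydroxy-3-methoxy-6-pentyl-11H-dibenzo[b,e][1,4]dioxepin-11-one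
Product: 23 8-hydroxy-3-methoxy-1-pentanoyl-6-pentyl-11H-dibenzo[b,e][1,4]dioxepin-11-one
Conditions: 3 M aq. HCl, THF, 50 °C
Reagents that add atoms: water, O
Why: Acid-catalysed ketal hydrolysis to the aryl ketone; the aryl ester lactone should survive aqueous acid at this temperature.

Step 16
Reactants: 23 8-hydroxy-3-methoxy-1-pentanoyl-6-pentyl-11H-dibenzo[b,e][1,4]dioxepin-11-one
Product: 24 2-(2,4-dihydroxy-6-pentylphenoxy)-4-methoxy-6-pentanoylbenzoic acid
Conditions: LiOH (4 equiv), degassed THF/H2O, 0 °C → rt, Ar; then 1 M HCl to pH 2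
Reagents that add atoms: lithium hydroxide, [Li+].[OH-]
Why: Saponification of the aryl ester lactone with neighbouring-group help: hydroxide adds to the ortho ketone, the hydrate anion attacks the lactone carbonyl and expels the ring A phenoxide, and acidification gives the open keto acid.

Compound list
1 | olivetol (5-pentylbenzene-1,3-diol) | CCCCCc1cc(O)cc(O)c1 | starting material
2 | 2,4-dihydroxy-6-pentylbenzaldehyde | CCCCCc1cc(O)cc(O)c1C=O | intermediate
3 | 4-(benzyloxy)-2-hydroxy-6-pentylbenzaldehyde | CCCCCc1cc(OCc2ccccc2)cc(O)c1C=O | intermediate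
4 | 4-(benzyloxy)-2-(methoxymethoxy)-6-pentylbenzaldehyde | CCCCCc1cc(OCc2ccccc2)cc(OCOC)c1C=O | intermediate
5 | 4-(benzyloxy)-2-(methoxymethoxy)-6-pentylphenyl formate (aryl formate, not isolated) | CCCCCc1cc(OCc2ccccc2)cc(OCOC)c1OC=O | intermediate
6 | 4-(benzyloxy)-2-(methoxymethoxy)-6-pentylphenol | CCCCCc1cc(OCc2ccccc2)cc(OCOC)c1O | intermediate
7 | trichloroethylene | ClC=C(Cl)Cl | starting material
8 | 5-(benzyloxy)-2-{[(E)-1,2-dichloroethenyl]oxy}-1-(methoxymethoxy)-3-pentylbenzene | CCCCCc1cc(OCc2ccccc2)cc(OCOC)c1O/C(Cl)=C\Cl | intermediate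
9 | 5-(benzyloxy)-2-{[(E)-1,2-dichloroethenyl]oxy}-3-pentylphenol | CCCCCc1cc(OCc2ccccc2)cc(O)c1O/C(Cl)=C\Cl | intermediate
10 | lithium 5-(benzyloxy)-2-[(lithioethynyl)oxy]-3-pentylphenolate (dilithium salt, not isolated) | [Li]C#COc1c(CCCCC)cc(OCc2ccccc2)cc1O[Li] | intermediate
11 | 5-(benzyloxy)-2-(ethynyloxy)-3-pentylphenol | CCCCCc1cc(OCc2ccccc2)cc(O)c1OC#C | intermediate
12 | hept-1-yn-3-ol (racemic) | CCCCC(O)C#C | starting material
13 | hept-1-yn-3-one | CCCCC(=O)C#C | intermediate
14 | 2-butyl-2-ethynyl-1,3-dioxolane | CCCCC1(C#C)OCCO1 | intermediate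
15 | [(2-butyl-1,3-dioxolan-2-yl)ethynyl]lithium (lithium acetylide, not isolated) | [Li]C#CC1(CCCC)OCCO1 | intermediate
16 | 3-(2-butyl-1,3-dioxolan-2-yl)prop-2-ynoic acid | CCCCC1(C#CC(=O)O)OCCO1 | intermediate
17 | 5-(benzyloxy)-2-(ethynyloxy)-3-pentylphenyl 3-(2-butyl-1,3-dioxolan-2-yl)prop-2-ynoate | CCCCCc1cc(OCc2ccccc2)cc(OC(=O)C#CC3(CCCC)OCCO3)c1OC#C | intermediate
18 | chloroacetaldehyde dimethyl acetal (2-chloro-1,1-dimethoxyethane) | COC(CCl)OC | starting material
19 | sodium methoxyacetylide (not isolated) | [Na]C#COC | intermediate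
20 | methoxyethyne | COC#C | intermediate
21 | 8-(benzyloxy)-1-(2-butyl-1,3-dioxolan-2-yl)-3-methoxy-6-pentyl-11H-dibenzo[b,e][1,4]dioxepin-11-one | CCCCCc1cc(OCc2ccccc2)cc3OC(=O)c4c(C5(CCCC)OCCO5)cc(OC)cc4Oc13 | intermediate
22 | 1-(2-butyl-1,3-dioxolan-2-yl)-8-hydroxy-3-methoxy-6-pentyl-11H-dibenzo[b,e][1,4]dioxepin-11-one | CCCCCc1cc(O)cc3OC(=O)c4c(C5(CCCC)OCCO5)cc(OC)cc4Oc13 | intermediate
23 | 8-hydroxy-3-methoxy-1-pentanoyl-6-pentyl-11H-dibenzo[b,e][1,4]dioxepin-11-one | CCCCCc1cc(O)cc3OC(=O)c4c(C(=O)CCCC)cc(OC)cc4Oc13 | intermediate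
24 | 2-(2,4-dihydroxy-6-pentylphenoxy)-4-methoxy-6-pentanoylbenzoic acid | CCCCCc1cc(O)cc(O)c1Oc1cc(OC)cc(C(=O)CCCC)c1C(=O)O | target

Total step count: 16.
Longest linear sequence: 12 steps (steps 1–7, 11, 13–16).

Steps most likely to fail

1. Step 13 (the proposed new method). The seven-membered oxidative coupling may be slower than trimerisation of methoxyethyne or oligomerisation of the terminal ethynyl ether, and insertion may occur with the opposite orientation. The fallback uses known chemistry and builds the diaryl ether by aromatic substitution instead of cycloaddition. It sets out from phenol 6 and returns at target 24.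
   - Purchased 1-bromo-3-fluoro-5-methoxybenzene (COc1cc(F)cc(Br)c1) is lithiated between the two halogens with LDA (THF, −78 °C) and formylated with DMF to give 2-bromo-6-fluoro-4-methoxybenzaldehyde F1.
   - Nucleophilic aromatic substitution of the aldehyde-activated fluoride by 6 (K2CO3, DMF, 80 °C) gives 2-[4-(benzyloxy)-2-(methoxymethoxy)-6-pentylphenoxy]-6-bromo-4-methoxybenzaldehyde F2.
   - Pinnick oxidation (NaClO2, NaH2PO4, 2-methylbut-2-ene, t-BuOH/H2O) gives 2-[4-(benzyloxy)-2-(methoxymethoxy)-6-pentylphenoxy]-6-bromo-4-methoxybenzoic acid F3.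
   - Bromine–lithium exchange on the lithium carboxylate (n-BuLi, 2.2 equiv, THF, −90 °C) and acylation with N-methoxy-N-methylpentanamide give 2-[4-(benzyloxy)-2-(methoxymethoxy)-6-pentylphenoxy]-4-methoxy-6-pentanoylbenzoic acid F4.
   - Aqueous HCl in THF removes the MOM group to give 2-[4-(benzyloxy)-2-hydroxy-6-pentylphenoxy]-4-methoxy-6-pentanoylbenzoic acid F5.
   - Hydrogenolysis of the benzyl ether (H2, Pd/C, EtOAc) gives 24.

2. Step 7. The phenoxide beside the forming chloroalkyne or ethynyl ether may add to the triple bond and cyclise, or the free hydroxy ethynyl ether may decompose during handling. The fallback never frees the phenol beside the alkyne. It sets out from 9 and returns at ester 17, bypassing 11 and step 11.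
   - Silylation of 9 (TBSCl, imidazole, DMF) gives tert-butyl(5-(benzyloxy)-2-{[(E)-1,2-dichloroethenyl]oxy}-3-pentylphenoxy)dimethylsilane F6. No silyl migration is possible because the neighbouring oxygen is already capped.
   - n-BuLi (2.3 equiv, THF, −78 → −40 °C) and a cold NH4Cl quench give [5-(benzyloxy)-2-(ethynyloxy)-3-pentylphenoxy](tert-butyl)dimethylsilane F7.
   - Acid 16 is converted with cyanuric fluoride and pyridine (CH2Cl2, 0 °C) into 3-(2-butyl-1,3-dioxolan-2-yl)prop-2-ynoyl fluoride F8.
   - Fluoride-catalysed acylation of silyl ether F7 with F8 (catalytic TBAF, THF, −20 °C) gives 17 directly; the phenoxide set free is trapped by the acyl fluoride as it forms.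

3. Step 16. Under base the enolate of the pentanoyl ketone may attack the aryl ester in an intramolecular Claisen condensation, or the electron-rich diphenolate may be oxidised by air, in competition with hydroxide opening. The fallback opens the lactone while the ketone is still masked. It sets out from 22 and returns at 24, bypassing 23.
   - LiOH (THF/H2O/MeOH, 50 °C, Ar) saponifies the lactone of 22 to give 2-(2-butyl-1,3-dioxolan-2-yl)-6-(2,4-dihydroxy-6-pentylphenoxy)-4-methoxybenzoic acid F9.
   - Aqueous HCl in THF (50 °C) then hydrolyses the ketal, helped by the neighbouring carboxyl group, to give 24.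

Further compounds
F1 | step 13 | 2-bromo-6-fluoro-4-methoxybenzaldehyde | COc1cc(F)c(C=O)c(Br)c1
F2 | step 13 | 2-[4-(benzyloxy)-2-(methoxymethoxy)-6-pentylphenoxy]-6-bromo-4-methoxybenzaldehyde | CCCCCc1cc(OCc2ccccc2)cc(OCOC)c1Oc1cc(OC)cc(Br)c1C=O
F3 | step 13 | 2-[4-(benzyloxy)-2-(methoxymethoxy)-6-pentylphenoxy]-6-bromo-4-methoxybenzoic acid | CCCCCc1cc(OCc2ccccc2)cc(OCOC)c1Oc1cc(OC)cc(Br)c1C(=O)O
F4 | step 13 | 2-[4-(benzyloxy)-2-(methoxymethoxy)-6-pentylphenoxy]-4-methoxy-6-pentanoylbenzoic acid | CCCCCc1cc(OCc2ccccc2)cc(OCOC)c1Oc1cc(OC)cc(C(=O)CCCC)c1C(=O)O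
F5 | step 13 | 2-[4-(benzyloxy)-2-hydroxy-6-pentylphenoxy]-4-methoxy-6-pentanoylbenzoic acid | CCCCCc1cc(OCc2ccccc2)cc(O)c1Oc1cc(OC)cc(C(=O)CCCC)c1C(=O)O
F6 | step 7 | tert-butyl(5-(benzyloxy)-2-{[(E)-1,2-dichloroethenyl]oxy}-3-pentylphenoxy)dimethylsilane | CCCCCc1cc(OCc2ccccc2)cc(O[Si](C)(C)C(C)(C)C)c1O/C(Cl)=C\Cl
F7 | step 7 | [5-(benzyloxy)-2-(ethynyloxy)-3-pentylphenoxy](tert-butyl)dimethylsilane | CCCCCc1cc(OCc2ccccc2)cc(O[Si](C)(C)C(C)(C)C)c1OC#C
F8 | step 7 | 3-(2-butyl-1,3-dioxolan-2-yl)prop-2-ynoyl fluoride | CCCCC1(C#CC(F)=O)OCCO1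
F9 | step 16 | 2-(2-butyl-1,3-dioxolan-2-yl)-6-(2,4-dihydroxy-6-pentylphenoxy)-4-methoxybenzoic acid | CCCCCc1cc(O)cc(O)c1Oc1cc(OC)cc(C2(CCCC)OCCO2)c1C(=O)O
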